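The cyclopentenone ring (C1 carbonyl, C2 OMe, C3 aryl, C4 spiro carbon, C5 OMe/aryl) is cut at C1–C2 and C3–C4 into an aryl ynol ether (C2≡C3) and an enantioenriched β-keto ester (C4 ketone, C5, C1 ester). The key step exploits the fact that the oxirane oxygen on C4 stands in an aldol relation to the C1 ketone across quaternary C5: a nickel-catalysed reductive [3+2] annulation adds C3 to the C4 ketone and C2 to the C1 ester in one operation, closing the ring and setting C4 under control of C5. C5 comes from an asymmetric alkynylation; the oxirane is closed from the C4 carbinol and its acetoxymethyl arm.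

Key step: step 7

Remark: the ring numbering C1–C5 defined above is used throughout. The ligand enantiomer in step 3 is assumed to be the one that delivers the (R)-alcohol 7; if the sense of induction is the opposite, its antipode is used.

Step 1
Reactants: 1 4-iodophenol
Product: 2 (4-iodophenoxy)triisopropylsilane
Conditions: TIPSCl, imidazole, DMF, rt
Reagents that add atoms: triisopropylsilyl chloride, CC(C)[Si](Cl)(C(C)C)C(C)C
Why: Imidazole-mediated O-silylation should mask the phenol as a base-stable aryl silyl ether for the organometallic steps; no stereocentre is involved.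

Step 2
Reactants: 2 (4-iodophenoxy)triisopropylsilane; 3 dimethyl oxalate
Product: 5 methyl 2-oxo-2-[4-(triisopropylsilyloxy)phenyl]acetate, via arylmagnesium chloride 4 (not isolated)
Conditions: iPrMgCl·LiCl, THF, 0 °C; then added to 3 (3 equiv), THF, −78 °C
Reagents that add atoms: none
Why: Iodine–magnesium exchange followed by inverse addition to excess oxalate should stop at mono-acylation (nucleophilic acyl substitution) and give the aryl α-keto ester.

Step 3
Reactants: 5 methyl 2-oxo-2-[4-(triisopropylsilyloxy)phenyl]acetate; 6 ethynyltrimethylsilane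
Product: 7 methyl (2R)-2-hydroxy-2-[4-(triisopropylsilyloxy)phenyl]-4-(trimethylsilyl)but-3-ynoate
Conditions: Zn(OTf)2 (20 mol%), (1S,2S)- or (1R,2R)-2-(dimethylamino)-1-(4-nitrophenyl)-3-(tert-butyldimethylsilyloxy)propan-1-ol (22 mol%), Et3N (30 mol%), toluene, 60 °C, sealed tube
Reagents that add atoms: none
Why: Catalytic enantioselective alkynylation of an α-keto ester by a zinc acetylide formed in situ should set the C5 stereocentre, the amino alcohol ligand selecting the ketone face.

Step 4
Reactants: 7 methyl (2R)-2-hydroxy-2-[4-(triisopropylsilyloxy)phenyl]-4-(trimethylsilyl)but-3-ynoate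
Product: 9 methyl (2S)-2-methoxy-2-[4-(triisopropylsilyloxy)phenyl]but-3-ynoate, via silylalkyne methyl ether 8 (not isolated)
Conditions: NaH, MeI, THF/DMF, 0 °C; then K2CO3, MeOH, rt
Reagents that add atoms: iodomethane, CI
Why: Williamson O-methylation of the tertiary alkoxide followed by methanolytic protodesilylation of the alkynylsilane should give the terminal alkyne without touching C5 (the descriptor changes only because the CIP priorities change).

Step 5
Reactants: 9 methyl (2S)-2-methoxy-2-[4-(triisopropylsilyloxy)phenyl]but-3-ynoate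
Product: 10 methyl (2R)-4-acetoxy-2-methoxy-3-oxo-2-[4-(triisopropylsilyloxy)phenyl]butanoate
Conditions: Ph3PAuNTf2 (5 mol%), 8-methylquinoline N-oxide (1.5 equiv), AcOH (5 equiv), PhCF3, rt
Reagents that add atoms: 8-methylquinoline N-oxide, Cc1cccc2ccc[n+]([O-])c12; acetic acid, CC(=O)O
Why: Gold-catalysed N-oxide oxidation of the terminal alkyne should place oxygen on the internal carbon (C4) and give an α-oxo gold carbene at the terminal carbon, which inserts into the O–H bond of acetic acid to give the acetoxymethyl ketone.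

Step 6
Reactants: 2 (4-iodophenoxy)triisopropylsilane; 11 2-chloro-1,1-dimethoxyethane
Product: 14 triisopropyl[4-(methoxyethynyl)phenoxy]silane, via lithium methoxyacetylide 12 (not isolated), via methoxyethynylzinc chloride 13 (not isolated)
Conditions: 11, LiNEt2 (3.1 equiv), THF, 0 °C; ZnCl2, 0 °C; then 2, Pd(PPh3)4 (5 mol%), rt
Reagents that add atoms: none
Why: Double elimination from the chloroacetal gives the methoxyacetylide, whose zinc derivative should undergo Negishi coupling with the aryl iodide to give the aryl ynol ether, which is used without storage.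

Step 7
Reactants: 10 methyl (2R)-4-acetoxy-2-methoxy-3-oxo-2-[4-(triisopropylsilyloxy)phenyl]butanoate; 14 triisopropyl[4-(methoxyethynyl)phenoxy]silane
Product: 15 (4R,5R)-4-(acetoxymethyl)-4-hydroxy-2,5-dimethoxy-3,5-bis[4-(triisopropylsilyloxy)phenyl]cyclopent-2-en-1-one
Conditions: Ni(COD)2 (15 mol%), PBu3 (30 mol%), Et3B (3 equiv), THF/MeOH 8:1, 50 °C, slow addition of 14
Reagents that add atoms: none
Why: Proposed new method: zerovalent nickel should couple the polarised ynol ether 14 with the doubly activated C4 ketone of 10 by oxidative cyclisation (C3–C4 bond; nickel on C2 and on the C4 oxygen), methanol then cleaves the Ni–O bond and the freed alkenylnickel methoxide attacks the C1 methyl ester in a 5-exo-trig acyl substitution that closes the cyclopentenone (C1–C2 bond) and expels methoxide, after which Et3B returns divalent nickel to the zerovalent state by ethyl transfer and β-hydride elimination. The closest known reaction type is the nickel-catalysed reductive [3+2] cycloaddition of enoates with alkynes under the same Et3B/MeOH conditions, here with a ketone C=O in place of the enoate C=C; nickel-catalysed reductive couplings of carbonyl compounds with ynamides show the same regiochemistry, with C–C bond formation at the alkyne carbon remote from the heteroatom. The new C4 stereocentre is set in the C3–C4 bond formation by 1,2-induction from C5: in the Felkin–Anh arrangement C3 approaches anti to the C5 aryl group while the C4 carbonyl is turned away from the C5–OMe dipole, which after ring closure places the C4 hydroxyl cis to the C5 aryl group and the acetoxymethyl arm cis to C5–OMe, as the target requires. The step needs regioselectivity (C3, not C2, to the ketone), which the oxygen substituent of the ynol ether should secure, and chemoselectivity for the ketone over the two ester carbonyls, which its higher electrophilicity should secure; the acetate keeps the primary oxygen from lactonising onto the C1 ester, which would lock the ketone in a ring and reverse the facial bias.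

Step 8
Reactants: 15 (4R,5R)-4-(acetoxymethyl)-4-hydroxy-2,5-dimethoxy-3,5-bis[4-(triisopropylsilyloxy)phenyl]cyclopent-2-en-1-one
Product: 16 (4R,5R)-4-hydroxy-4-(hydroxymethyl)-2,5-dimethoxy-3,5-bis[4-(triisopropylsilyloxy)phenyl]cyclopent-2-en-1-one
Conditions: K2CO3 (0.2 equiv), MeOH, 0 °C
Reagents that add atoms: none
Why: Base-catalysed transesterification should remove the primary acetate at low temperature, where the aryl triisopropylsilyl ethers survive and retro-aldol opening of the tertiary aldol is slow.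

Step 9
Reactants: 16 (4R,5R)-4-hydroxy-4-(hydroxymethyl)-2,5-dimethoxy-3,5-bis[4-(triisopropylsilyloxy)phenyl]cyclopent-2-en-1-one
Product: 18 (3R,4R)-4,6-dimethoxy-4,7-bis[4-(triisopropylsilyloxy)phenyl]-1-oxaspiro[2.4]hept-6-en-5-one, via primary methanesulfonate 17 (not isolated)
Conditions: MsCl (1.05 equiv), Et3N, CH2Cl2, −20 °C; then DBU, 0 °C to rt
Reagents that add atoms: none
Why: Selective sulfonylation of the primary hydroxyl followed by intramolecular Williamson etherification (3-exo-tet) by the tertiary C4 oxygen should close the spiro-oxirane with retention at C4, since no bond to C4 is broken.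

Step 10
Reactants: 18 (3R,4R)-4,6-dimethoxy-4,7-bis[4-(triisopropylsilyloxy)phenyl]-1-oxaspiro[2.4]hept-6-en-5-one
Product: 19 (3R,4R)-4,7-bis(4-hydroxyphenyl)-4,6-dimethoxy-1-oxaspiro[2.4]hept-6-en-5-one
Conditions: TBAF (2.2 equiv), AcOH (2.2 equiv), THF, 0 °C
Reagents that add atoms: none
Why: Fluoride-mediated cleavage of the two aryl silyl ethers under acetic acid buffering should free the phenols without exposing the acid-labile allylic oxirane to acid or to free phenoxide.

Compound list
1 | 4-iodophenol | Oc1ccc(I)cc1 | starting material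
2 | (4-iodophenoxy)triisopropylsilane | CC(C)[Si](Oc1ccc(I)cc1)(C(C)C)C(C)C | intermediate
3 | dimethyl oxalate | COC(=O)C(=O)OC | starting material
4 | chloro[4-(triisopropylsilyloxy)phenyl]magnesium (LiCl complex) | CC(C)[Si](Oc1ccc([Mg]Cl)cc1)(C(C)C)C(C)C | intermediate
5 | methyl 2-oxo-2-[4-(triisopropylsilyloxy)phenyl]acetate | COC(=O)C(=O)c1ccc(O[Si](C(C)C)(C(C)C)C(C)C)cc1 | intermediate
6 | ethynyltrimethylsilane | C#C[Si](C)(C)C | starting material
7 | methyl (2R)-2-hydroxy-2-[4-(triisopropylsilyloxy)phenyl]-4-(trimethylsilyl)but-3-ynoate | C[Si](C)(C)C#C[C@](O)(c1ccc(O[Si](C(C)C)(C(C)C)C(C)C)cc1)C(=O)OC | intermediate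
8 | methyl (2R)-2-methoxy-2-[4-(triisopropylsilyloxy)phenyl]-4-(trimethylsilyl)but-3-ynoate | C[Si](C)(C)C#C[C@](OC)(c1ccc(O[Si](C(C)C)(C(C)C)C(C)C)cc1)C(=O)OC | intermediate
9 | methyl (2S)-2-methoxy-2-[4-(triisopropylsilyloxy)phenyl]but-3-ynoate | C#C[C@](OC)(c1ccc(O[Si](C(C)C)(C(C)C)C(C)C)cc1)C(=O)OC | intermediate
10 | methyl (2R)-4-acetoxy-2-methoxy-3-oxo-2-[4-(triisopropylsilyloxy)phenyl]butanoate | CC(=O)OCC(=O)[C@](OC)(c1ccc(O[Si](C(C)C)(C(C)C)C(C)C)cc1)C(=O)OC | intermediate
11 | 2-chloro-1,1-dimethoxyethane | COC(CCl)OC | starting material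
12 | lithium methoxyacetylide | COC#C[Li] | intermediate
13 | chloro(methoxyethynyl)zinc | COC#C[Zn]Cl | intermediate
14 | triisopropyl[4-(methoxyethynyl)phenoxy]silane | COC#Cc1ccc(O[Si](C(C)C)(C(C)C)C(C)C)cc1 | intermediate
15 | (4R,5R)-4-(acetoxymethyl)-4-hydroxy-2,5-dimethoxy-3,5-bis[4-(triisopropylsilyloxy)phenyl]cyclopent-2-en-1-one | COC1=C(c2ccc(O[Si](C(C)C)(C(C)C)C(C)C)cc2)[C@@](O)(COC(C)=O)[C@](OC)(c2ccc(O[Si](C(C)C)(C(C)C)C(C)C)cc2)C1=O | intermediate
16 | (4R,5R)-4-hydroxy-4-(hydroxymethyl)-2,5-dimethoxy-3,5-bis[4-(triisopropylsilyloxy)phenyl]cyclopent-2-en-1-one | COC1=C(c2ccc(O[Si](C(C)C)(C(C)C)C(C)C)cc2)[C@@](O)(CO)[C@](OC)(c2ccc(O[Si](C(C)C)(C(C)C)C(C)C)cc2)C1=O | intermediate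
17 | (4R,5R)-4-hydroxy-2,5-dimethoxy-4-[(methylsulfonyloxy)methyl]-3,5-bis[4-(triisopropylsilyloxy)phenyl]cyclopent-2-en-1-one | COC1=C(c2ccc(O[Si](C(C)C)(C(C)C)C(C)C)cc2)[C@@](O)(COS(C)(=O)=O)[C@](OC)(c2ccc(O[Si](C(C)C)(C(C)C)C(C)C)cc2)C1=O | intermediate
18 | (3R,4R)-4,6-dimethoxy-4,7-bis[4-(triisopropylsilyloxy)phenyl]-1-oxaspiro[2.4]hept-6-en-5-one | COC1=C(c2ccc(O[Si](C(C)C)(C(C)C)C(C)C)cc2)[C@@]2(CO2)[C@](OC)(c2ccc(O[Si](C(C)C)(C(C)C)C(C)C)cc2)C1=O | intermediate
19 | (3R,4R)-4,7-bis(4-hydroxyphenyl)-4,6-dimethoxy-1-oxaspiro[2.4]hept-6-en-5-one | COC1=C(c2ccc(O)cc2)[C@@]2(CO2)[C@](OC)(c2ccc(O)cc2)C1=O | target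

Total step count: 10. Longest linear sequence: 9 steps (steps 1–5 and 7–10); step 6 is the side branch.

Steps most likely to fail

Step 7 (Proposed new method). What may go wrong:
- The hindered ketone may fail to enter oxidative cyclisation, so that the ynol ether oligomerises on nickel instead.
- C2 rather than C3 may add to the ketone.
- Facial selectivity at C4 may be poor.
- Acyl transfer may occur from the acetate instead of the methyl ester.

The fallback uses known chemistry, sets out from 2 and 9 and returns at 15. The Grignard reagent 4 made from 2 is acylated with N,2-dimethoxy-N-methylacetamide to give 2-methoxy-1-[4-(triisopropylsilyloxy)phenyl]ethan-1-one F1. Its lithium enolate (LiN(SiMe3)2, THF, −78 °C) undergoes Claisen condensation with ester 9 to give (4S)-2,4-dimethoxy-1,4-bis[4-(triisopropylsilyloxy)phenyl]hex-5-yne-1,3-dione F2. O-Sulfonylation of the enolate of F2 (NaH, PhNTf2) at the less hindered aryl ketone oxygen should give (1E,4S)-2,4-dimethoxy-3-oxo-1,4-bis[4-(triisopropylsilyloxy)phenyl]hex-1-en-5-yn-1-yl trifluoromethanesulfonate F3, with the triflate cis to the C1 acyl group. Gold-catalysed oxidation of the alkyne as in step 5 gives (1E,4R)-6-acetoxy-2,4-dimethoxy-3,5-dioxo-1,4-bis[4-(triisopropylsilyloxy)phenyl]hex-1-en-1-yl trifluoromethanesulfonate F4. An intramolecular Nozaki–Hiyama–Kishi reaction (CrCl2, NiCl2 cat., DMF) then adds the alkenyl carbon C3 to the C4 ketone and closes the ring to 15, with the same sense of 1,2-induction expected.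

Step 5. What may go wrong: the gold carbene may be captured intramolecularly by the neighbouring C5 methoxy oxygen or the ester carbonyl instead of by acetic acid, or the N-oxide may attack the hindered internal alkyne carbon too slowly.

The fallback sets out from 9 and returns at 10. Markovnikov hydration of the alkyne (Ph3PAuNTf2 cat., H2O, dioxane, 60 °C) gives methyl (2R)-2-methoxy-3-oxo-2-[4-(triisopropylsilyloxy)phenyl]butanoate F5. Kinetic enolisation, possible only toward the methyl group (LiN(SiMe3)2, Me3SiCl, THF, −78 °C), gives methyl (2R)-2-methoxy-2-[4-(triisopropylsilyloxy)phenyl]-3-(trimethylsilyloxy)but-3-enoate F6. Rubottom-type acetoxylation with Pb(OAc)4 (CH2Cl2, 0 °C) gives 10.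

Step 3. What may go wrong: enantioselectivity or conversion may be insufficient with the electron-rich aryl keto ester and the volatile silylacetylene.

The fallback sets out from 5 and returns at 9. Addition of ethynylmagnesium bromide (THF, −78 °C) gives racemic methyl 2-hydroxy-2-[4-(triisopropylsilyloxy)phenyl]but-3-ynoate F7. O-Methylation (NaH, MeI, THF/DMF) gives racemic methyl 2-methoxy-2-[4-(triisopropylsilyloxy)phenyl]but-3-ynoate F8. Preparative supercritical-fluid chromatography on a chiral stationary phase separates 9 from its enantiomer, methyl (2R)-2-methoxy-2-[4-(triisopropylsilyloxy)phenyl]but-3-ynoate F9.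

Further compounds
F1 | step 7 | 2-methoxy-1-[4-(triisopropylsilyloxy)phenyl]ethan-1-one | COCC(=O)c1ccc(O[Si](C(C)C)(C(C)C)C(C)C)cc1
F2 | step 7 | (4S)-2,4-dimethoxy-1,4-bis[4-(triisopropylsilyloxy)phenyl]hex-5-yne-1,3-dione | C#C[C@](OC)(c1ccc(O[Si](C(C)C)(C(C)C)C(C)C)cc1)C(=O)C(OC)C(=O)c1ccc(O[Si](C(C)C)(C(C)C)C(C)C)cc1
F3 | step 7 | (1E,4S)-2,4-dimethoxy-3-oxo-1,4-bis[4-(triisopropylsilyloxy)phenyl]hex-1-en-5-yn-1-yl trifluoromethanesulfonate | C#C[C@](OC)(c1ccc(O[Si](C(C)C)(C(C)C)C(C)C)cc1)C(=O)/C(OC)=C(\OS(=O)(=O)C(F)(F)F)c1ccc(O[Si](C(C)C)(C(C)C)C(C)C)cc1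
F4 | step 7 | (1E,4R)-6-acetoxy-2,4-dimethoxy-3,5-dioxo-1,4-bis[4-(triisopropylsilyloxy)phenyl]hex-1-en-1-yl trifluoromethanesulfonate | CC(=O)OCC(=O)[C@](OC)(c1ccc(O[Si](C(C)C)(C(C)C)C(C)C)cc1)C(=O)/C(OC)=C(\OS(=O)(=O)C(F)(F)F)c1ccc(O[Si](C(C)C)(C(C)C)C(C)C)cc1
F5 | step 5 | methyl (2R)-2-methoxy-3-oxo-2-[4-(triisopropylsilyloxy)phenyl]butanoate | CC(=O)[C@](OC)(c1ccc(O[Si](C(C)C)(C(C)C)C(C)C)cc1)C(=O)OC
F6 | step 5 | methyl (2R)-2-methoxy-2-[4-(triisopropylsilyloxy)phenyl]-3-(trimethylsilyloxy)but-3-enoate | C=C(O[Si](C)(C)C)[C@](OC)(c1ccc(O[Si](C(C)C)(C(C)C)C(C)C)cc1)C(=O)OC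
F7 | step 3 | methyl 2-hydroxy-2-[4-(triisopropylsilyloxy)phenyl]but-3-ynoate (racemic) | C#CC(O)(c1ccc(O[Si](C(C)C)(C(C)C)C(C)C)cc1)C(=O)OC
F8 | step 3 | methyl 2-methoxy-2-[4-(triisopropylsilyloxy)phenyl]but-3-ynoate (racemic) | C#CC(OC)(c1ccc(O[Si](C(C)C)(C(C)C)C(C)C)cc1)C(=O)OC
F9 | step 3 | methyl (2R)-2-methoxy-2-[4-(triisopropylsilyloxy)phenyl]but-3-ynoate (unwanted enantiomer) | C#C[C@@](OC)(c1ccc(O[Si](C(C)C)(C(C)C)C(C)C)cc1)C(=O)OC
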